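A bench chemist like you has the earlier runs in hand and must call two flasks that differ in temperature.

| flask | free monomer | initiator | temperature | remark | time |
|---|---|---|---|---|---|
| amber | 0.22 M | 2.8 mM | 45 °C | run made earlier |  |
| blue | 0.22 M | 4.1 mM | 58 °C | run made earlier |  |
| green | 0.11 M | 5.5 mM | 45 °C | run made earlier |  |
| south-west | 0.22 M | 5.5 mM | 50 °C |  | 2.5 d |
| north-west | 0.22 M | 5.5 mM | 65 °C |  | 2.5 d |

| run | time / d | monomer in chains / % |
|---|---|---|
| amber | 0.208 | 3 |
| amber | 0.625 | 17 |
| amber | 1.04 | 18 |
| amber | 1.67 | 22 |
| amber | 2.50 | 29 |
| amber | 3.00 | 31 |
| blue | 0.500 | 22 |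
| blue | 1.04 | 26 |
| blue | 1.67 | 22 |
| blue | 2.08 | 23 |
| blue | 2.50 | 22 |
| blue | 3.00 | 26 |
| green | 0.625 | 29 |
| green | 1.25 | 43 |
| green | 1.67 | 46 |
| green | 2.50 | 54 |
| green | 3.00 | 52 |

(scatter of a reading: 2 percentage points)

* the flask with the highest amount of monomer in chains, in percent of the free monomer charged ("all alike" if they lie within 1.5 percentage points) (south-west / north-west / all alike)
* final monomer in chains, as a percentage of the free monomer charged, in south-west
* final monomer in chains, as a percentage of the free monomer charged, in north-west

- the analysis behind the earlier runs scatters by 2 percentage points, standard deviation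

Begin with how the runs end. Blue reads 22% at 0.500 d and 26% at 3.00 d, and green's last two readings are 54% and 52%. The rule of thumb I would reach for says that, at one temperature, the plateau goes as the square root of the initiator-to-monomer ratio of the charge. So you divide the mean of the last two readings by that root and call the result the plateau height.

Green gives 2.37 and amber 2.66, both at 45 °C, though green's ratio is 3.93 times amber's. Amber was still rising, so its height is not yet a plateau height, and I go on with green's, whose last two readings differ by 2 percentage points. Blue marks the border: its height is 1.76, a ratio of 0.743 to green's. Green's height would put blue at 32.4%, yet it reads 24.0%, against a scatter of 2 points. The height does not cross temperatures unchanged.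

My own reckoning keeps the root and lets the height fall by a constant factor per degree. South-west at 50 °C gets 2.11, hence 33.4%. North-west at 65 °C lies beyond blue, so this is extrapolation: 1.50, the plateau height for that temperature, plateau share over the root of the charge ratio, hence 23.7%. South-west stands higher, by 9.7 points, against a margin of 1.5 points.

The forecast names south-west, with 36% there and 16% in north-west, which is lower than my figure, and it argues: “Hotter therefore means a lower final yield”.

The flask gives south-west as highest, with 39.3% there and 24.2% in north-west.

    free monomer + initiator → living end + monomer in chains (k = 4.80 M⁻¹ h⁻¹, Ea = 58.0 kJ mol⁻¹)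
    free monomer + living end → monomer in chains + living end, rate k2*[living end]*[free monomer] (k = 10.0 M⁻¹ h⁻¹, Ea = 52.0 kJ mol⁻¹)
    initiator → spent initiator (k = 0.380 h⁻¹, Ea = 94.0 kJ mol⁻¹)
    free monomer + monomer in chains → side product (k = 0.330 M⁻¹ h⁻¹, Ea = 84.0 kJ mol⁻¹)
    (constants at 50 °C)

In north-west at 2.50 d, side product holds 75.8% of the charge and free monomer 0.0180%, which makes the share in chains a selectivity. North-west's own height comes to 1.53, beside my 1.50. Carried to the same flask with 0.022 M of initiator, 1.50 gives 47.3%, and that flask stands at 54.8%.

All runs are calculated with made-up constants; scatter was added.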